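Ring B, the cyclohexadienone (C1 carbonyl, C2 methyl-bearing, C3 and C5 enol carbons, C4 quaternary, C6 bridge-bearing), is an enolised 1,3,5-trione that cannot aromatise: a folded 2,2-disubstituted 3,5-dioxoheptanoate. The route rests on cutting C2–C3, where C3 is a carboxyl-level carbon on C4 and C2 the CH2 of a propionyl end. One Dieckmann-type Claisen closure of the dianion of open-chain triketo ester 10 should deliver ring B with all three oxygens and the intact C4 centre. The chain is assembled masked (two carbinols, one alkyne); C4 is set by chelate-controlled Fráter–Seebach chemistry. An ortho-quinone methide from aromatic ring A then forges the methylene bridge.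

Key step: step 7

Assumption: ring B is written in the tautomer of the target SMILES and 10 as its triketone. These tautomers interconvert freely and none of them involves C4.

Step 1
Reactants: 1 methyl 4-methyl-3-oxopentanoate
Product: 2 methyl (3R)-3-hydroxy-4-methylpentanoate
Conditions: RuCl2[(S)-BINAP] (cat.), H2 (50 atm), MeOH, 50 °C
Reagents that add atoms: none
Why: Noyori asymmetric hydrogenation of a chelating β-keto ester should deliver hydrogen to one carbonyl face; the (S)-ligand gives the arrangement that carries the descriptor R here, because isopropyl outranks CH2CO2Me.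

Step 2
Reactants: 2 methyl (3R)-3-hydroxy-4-methylpentanoate; 3 1-bromo-3-methylbut-2-ene (prenyl bromide)
Product: 4 methyl (2S,3S)-3-hydroxy-4-methyl-2-(3-methylbut-2-en-1-yl)pentanoate
Conditions: LiN(iPr)2 (2.2 equiv), THF, −78 → −20 °C; 3, DMPU, −78 → 0 °C; AcOH
Reagents that add atoms: none
Why: In this Fráter–Seebach alkylation the dilithio alkoxide–enolate forms a six-membered chelate whose isopropyl group shields one face, so the bromide should enter anti to it and give the 2,3-anti ester, whose C2 centre is erased again in step 4.

Step 3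
Reactants: 5 pent-2-yn-1-ol
Product: 6 pent-2-ynal
Conditions: MnO2 (excess), CH2Cl2, rt
Reagents that add atoms: none
Why: Heterogeneous MnO2 oxidation is selective for propargylic alcohols and stops at the aldehyde, which is volatile and is best used as a filtered, concentrated solution.

Step 4
Reactants: 4 methyl (2S,3S)-3-hydroxy-4-methyl-2-(3-methylbut-2-en-1-yl)pentanoate; 6 pent-2-ynal
Product: 7 methyl (2R)-2-[(1S)-1-hydroxy-2-methylpropyl]-2-(1-hydroxypent-2-yn-1-yl)-5-methylhex-4-enoate (both epimers at the propargylic carbinol)
Conditions: LiN(iPr)2 (2.3 equiv), THF, −78 → −10 °C; 6, −78 °C; AcOH, −78 °C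
Reagents that add atoms: none
Why: In this aldol addition of a Fráter–Seebach dianion, re-enolisation of 4 gives the same lithium chelate, now tetrasubstituted, and the aldehyde should again attack the face anti to the isopropyl group, which sets the quaternary carbon as R under control of the (S)-carbinol; the propargylic carbinol may form as both epimers because step 5 oxidises it.

Step 5
Reactants: 7 methyl (2R)-2-[(1S)-1-hydroxy-2-methylpropyl]-2-(1-hydroxypent-2-yn-1-yl)-5-methylhex-4-enoate
Product: 8 methyl (2R)-5-methyl-2-(2-methylpropanoyl)-2-(pent-2-ynoyl)hex-4-enoate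
Conditions: Dess–Martin periodinane (3 equiv), CH2Cl2, 0 °C → rt
Reagents that add atoms: none
Why: Dess–Martin oxidation is neutral and non-nucleophilic, so both secondary carbinols should go to ketones without retro-aldol cleavage, leaving the quaternary carbon, which has no α-hydrogen, as the only stereocentre.

Step 6
Reactants: 8 methyl (2R)-5-methyl-2-(2-methylpropanoyl)-2-(pent-2-ynoyl)hex-4-enoate
Product: 10 methyl (2S)-5-methyl-2-(2-methylpropanoyl)-2-(3-oxopentanoyl)hex-4-enoate, via diethylamino enaminone 9 (not isolated)
Conditions: Et2NH (1.1 equiv), CH2Cl2, 0 °C; then 1 M HCl, THF, rt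
Reagents that add atoms: water, O; diethylamine, CCNCC (held only in 9)
Why: Aza-Michael addition of a secondary amine to the ynone followed by acid hydrolysis of the vinylogous amide is a standard two-stage hydration that places the new oxygen on the β-carbon only and avoids π-acidic metals that could engage the 1,6-enyne.

Step 7
Reactants: 10 methyl (2S)-5-methyl-2-(2-methylpropanoyl)-2-(3-oxopentanoyl)hex-4-enoate
Product: 12 (4R)-3,5-dihydroxy-2-methyl-4-(3-methylbut-2-en-1-yl)-4-(2-methylpropanoyl)cyclohexa-2,5-dien-1-one, via dilithium dianion 11 (not isolated)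
Conditions: LiN(iPr)2 (3.3 equiv), THF, −78 → 0 °C; 1 M HCl, 0 °C
Reagents that add atoms: none
Why: The first equivalent of LiN(iPr)2 removes the proton between the two chain ketones and the second a propionyl CH2 proton, giving dianion 11, whose terminal carbon (future C2) adds to the methyl ester carbon on the quaternary centre (future C3); loss of LiOMe and deprotonation of the new trione by the third equivalent make the closure irreversible. The closest known reaction type is the Dieckmann-type Claisen cyclisation of 3,5-dioxoalkanoates and their gem-dialkyl analogues to cyclohexane-1,3,5-triones, the flask counterpart of the polyketide Claisen folding. The one ring formed closes in the 6-(enolendo)-exo-trig mode, which the Baldwin rules for enolates allow. No stereocentre is created: C4 bears no hydrogen and none of its four bonds is broken, so the configuration set in step 4 is carried over, the change of descriptor from S to R being a matter of priorities only. The step needs carbon over oxygen acylation (oxygen attack would give the six-membered enol lactone) and ester over isobutyryl ketone attack: the terminal carbanion of a lithium dianion is far more nucleophilic than its oxygens, the central carbon could only close a four-membered ring, and aldol addition to the hindered isopropyl ketone is reversible while the Claisen path is not. A non-nucleophilic amide base at low temperature is chosen so that the triacylated C4 is not cleaved by retro-Claisen attack.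

Step 8
Reactants: 13 phloroglucinol (benzene-1,3,5-triol); 14 2-methylpropanoyl chloride (isobutyryl chloride)
Product: 15 2-methyl-1-(2,4,6-trihydroxyphenyl)propan-1-one (phlorisobutyrophenone)
Conditions: AlCl3 (3 equiv), CH2Cl2/MeNO2, 0 → 40 °C; ice/aq. HCl
Reagents that add atoms: none
Why: In this Friedel–Crafts C-acylation of the electron-rich triol the first acyl group deactivates the ring, so monoacylation should prevail.

Step 9
Reactants: 15 2-methyl-1-(2,4,6-trihydroxyphenyl)propan-1-one; 3 1-bromo-3-methylbut-2-ene
Product: 16 2-methyl-1-[2,4,6-trihydroxy-3-(3-methylbut-2-en-1-yl)phenyl]propan-1-one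
Conditions: KOH (1 equiv), H2O, 0 °C → rt; 3 (1 equiv)
Reagents that add atoms: none
Why: Alkylation of the phloroglucinolate in water favours carbon attack because the oxygens are hydrogen-bonded; the two free ring positions are equivalent and one equivalent of bromide limits double prenylation.

Step 10
Reactants: 16 2-methyl-1-[2,4,6-trihydroxy-3-(3-methylbut-2-en-1-yl)phenyl]propan-1-one; 17 bis(dimethylamino)methane
Product: 18 1-[3-[(dimethylamino)methyl]-2,4,6-trihydroxy-5-(3-methylbut-2-en-1-yl)phenyl]-2-methylpropan-1-one
Conditions: CH2Cl2, 0 °C → rt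
Reagents that add atoms: none
Why: In this Mannich aminomethylation the acidic phenol protonates the aminal and releases the dimethyl(methylidene)ammonium ion, which can attack only the single free carbon of ring A.

Step 11
Reactants: 18 1-[3-[(dimethylamino)methyl]-2,4,6-trihydroxy-5-(3-methylbut-2-en-1-yl)phenyl]-2-methylpropan-1-one; 12 (4R)-3,5-dihydroxy-2-methyl-4-(3-methylbut-2-en-1-yl)-4-(2-methylpropanoyl)cyclohexa-2,5-dien-1-one
Product: 20 CNP0191741.1 (target, S at the quaternary carbon of ring B), via ortho-quinone methide 19 (not isolated)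
Conditions: 1,4-dioxane, 60 °C; dilute citric acid wash
Reagents that add atoms: none
Why: The acidic trione 12 protonates the benzylic amine, loss of dimethylamine gives ortho-quinone methide 19, and the enolate of 12 adds through C6, its only hydrogen-bearing ring carbon (Michael addition with rearomatisation of ring A), without touching C4, whose descriptor becomes S through priorities only.

Compound list
1 | methyl 4-methyl-3-oxopentanoate | COC(=O)CC(=O)C(C)C | starting material
2 | methyl (3R)-3-hydroxy-4-methylpentanoate | COC(=O)C[C@@H](O)C(C)C | intermediate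
3 | 1-bromo-3-methylbut-2-ene | CC(C)=CCBr | starting material
4 | methyl (2S,3S)-3-hydroxy-4-methyl-2-(3-methylbut-2-en-1-yl)pentanoate | COC(=O)[C@@H](CC=C(C)C)[C@@H](O)C(C)C | intermediate
5 | pent-2-yn-1-ol | CCC#CCO | starting material
6 | pent-2-ynal | CCC#CC=O | intermediate
7 | methyl (2R)-2-[(1S)-1-hydroxy-2-methylpropyl]-2-(1-hydroxypent-2-yn-1-yl)-5-methylhex-4-enoate, propargylic carbinol undefined | COC(=O)[C@@](CC=C(C)C)(C(O)C#CCC)[C@@H](O)C(C)C | intermediate
8 | methyl (2R)-5-methyl-2-(2-methylpropanoyl)-2-(pent-2-ynoyl)hex-4-enoate | COC(=O)[C@@](CC=C(C)C)(C(=O)C#CCC)C(=O)C(C)C | intermediate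
9 | methyl (2R)-2-[(E)-3-(diethylamino)pent-2-enoyl]-5-methyl-2-(2-methylpropanoyl)hex-4-enoate | COC(=O)[C@@](CC=C(C)C)(C(=O)/C=C(/N(CC)CC)CC)C(=O)C(C)C | intermediate
10 | methyl (2S)-5-methyl-2-(2-methylpropanoyl)-2-(3-oxopentanoyl)hex-4-enoate | CCC(=O)CC(=O)[C@@](CC=C(C)C)(C(=O)C(C)C)C(=O)OC | intermediate
11 | dilithium dianion of 10 (enolate geometries not fixed) | [Li+].[Li+].CC=C([O-])C=C([O-])[C@@](CC=C(C)C)(C(=O)C(C)C)C(=O)OC | intermediate
12 | (4R)-3,5-dihydroxy-2-methyl-4-(3-methylbut-2-en-1-yl)-4-(2-methylpropanoyl)cyclohexa-2,5-dien-1-one | O=C1C=C(O)[C@@](CC=C(C)C)(C(=O)C(C)C)C(O)=C1C | intermediate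
13 | phloroglucinol | Oc1cc(O)cc(O)c1 | starting material
14 | 2-methylpropanoyl chloride | CC(C)C(=O)Cl | starting material
15 | 2-methyl-1-(2,4,6-trihydroxyphenyl)propan-1-one | CC(C)C(=O)c1c(O)cc(O)cc1O | intermediate
16 | 2-methyl-1-[2,4,6-trihydroxy-3-(3-methylbut-2-en-1-yl)phenyl]propan-1-one | CC(C)=CCc1c(O)cc(O)c(C(=O)C(C)C)c1O | intermediate
17 | bis(dimethylamino)methane | CN(C)CN(C)C | starting material
18 | 1-[3-[(dimethylamino)methyl]-2,4,6-trihydroxy-5-(3-methylbut-2-en-1-yl)phenyl]-2-methylpropan-1-one | CC(C)=CCc1c(O)c(CN(C)C)c(O)c(C(=O)C(C)C)c1O | intermediate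
19 | ortho-quinone methide of ring A (3,5-dihydroxy-6-methylidene-2-(3-methylbut-2-en-1-yl)-4-(2-methylpropanoyl)cyclohexa-2,4-dien-1-one) | C=C1C(=O)C(CC=C(C)C)=C(O)C(C(=O)C(C)C)=C1O | intermediate
20 | CNP0191741.1 | CC(C)=CCc1c(O)c(CC2=C(O)[C@@](CC=C(C)C)(C(=O)C(C)C)C(O)=C(C)C2=O)c(O)c(C(=O)C(C)C)c1O | target

Total step count: 11. Longest linear sequence: 7 (steps 1, 2, 4, 5, 6, 7, 11).

Steps most likely to fail

**Step 7.**
- What may go wrong: the second deprotonation may stay incomplete, the enolate oxygen may acylate instead of the carbon, or liberated methoxide may cleave the triacylated carbon by retro-Claisen attack.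
- Fallback: it replaces the dianion by a masked monoanion and sets out from 8.
- DABCO-catalysed oxa-Michael addition of methanol should give the β-methoxy enone methyl (2R)-2-[(E)-3-methoxypent-2-enoyl]-5-methyl-2-(2-methylpropanoyl)hex-4-enoate F1.
- γ-Deprotonation with LiN(iPr)2 (THF, −78 → 0 °C) gives a dienolate that can reach the ester only through its γ-carbon. It closes the same bond to the ring B methyl enol ether (6R)-5-hydroxy-3-methoxy-4-methyl-6-(3-methylbut-2-en-1-yl)-6-(2-methylpropanoyl)cyclohexa-2,4-dien-1-one F2.
- Hydrolysis of this vinylogous ester (1 M HCl, THF, rt) comes back to the route at 12.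

**Step 4.**
- What may go wrong: enolisation of the α-branched ester may be sluggish, facial selectivity of the open chelate toward an aldehyde may be poor, or the dialkoxide may lose isobutyraldehyde by retro-aldol cleavage.
- Fallback: it moves the stereocontrol into a rigid ring and sets out from 4.
- Saponification (LiOH, THF/H2O) gives (2S,3S)-3-hydroxy-4-methyl-2-(3-methylbut-2-en-1-yl)pentanoic acid F3.
- Acid-catalysed acetalisation with pivalaldehyde gives the 2,6-cis dioxanone (2S,5S,6S)-2-tert-butyl-5-(3-methylbut-2-en-1-yl)-6-(propan-2-yl)-1,3-dioxan-4-one F4.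
- In its lithium enolate the tert-butyl and isopropyl groups block the same face, so 6 should add from the opposite face. The product is (2S,5S,6S)-2-tert-butyl-5-(1-hydroxypent-2-yn-1-yl)-5-(3-methylbut-2-en-1-yl)-6-(propan-2-yl)-1,3-dioxan-4-one F5.
- Acid methanolysis (MeOH, cat. TsOH) comes back to the route at 7.

**Step 11.**
- What may go wrong: the methylene unit may exchange between the two partners through retro-Michael and retro-Mannich steps, which leads to symmetrical dimers, and the C4 prenyl group may migrate sigmatropically on heating.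
- Fallback: it fixes the bridge carbon on ring A at the aldehyde level and sets out from 16.
- Vilsmeier–Haack formylation (POCl3, DMF; then water) gives 2,4,6-trihydroxy-3-(3-methylbut-2-en-1-yl)-5-(2-methylpropanoyl)benzaldehyde F6.
- Proline-catalysed Knoevenagel condensation with 12 is run in the presence of the Hantzsch ester diethyl 2,6-dimethyl-1,4-dihydropyridine-3,5-dicarboxylate (CH2Cl2, rt). The ester reduces the alkylidene as it forms, and the sequence comes back to the route at 20.

Further compounds
F1 | step 7 | methyl (2R)-2-[(E)-3-methoxypent-2-enoyl]-5-methyl-2-(2-methylpropanoyl)hex-4-enoate | COC(=O)[C@@](CC=C(C)C)(C(=O)/C=C(/OC)CC)C(=O)C(C)C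
F2 | step 7 | (6R)-5-hydroxy-3-methoxy-4-methyl-6-(3-methylbut-2-en-1-yl)-6-(2-methylpropanoyl)cyclohexa-2,4-dien-1-one | COC1=CC(=O)[C@@](CC=C(C)C)(C(=O)C(C)C)C(O)=C1C
F3 | step 4 | (2S,3S)-3-hydroxy-4-methyl-2-(3-methylbut-2-en-1-yl)pentanoic acid | OC(=O)[C@@H](CC=C(C)C)[C@@H](O)C(C)C
F4 | step 4 | (2S,5S,6S)-2-tert-butyl-5-(3-methylbut-2-en-1-yl)-6-(propan-2-yl)-1,3-dioxan-4-one | O=C1O[C@@H](C(C)(C)C)O[C@@H](C(C)C)[C@@H]1CC=C(C)C
F5 | step 4 | (2S,5S,6S)-2-tert-butyl-5-(1-hydroxypent-2-yn-1-yl)-5-(3-methylbut-2-en-1-yl)-6-(propan-2-yl)-1,3-dioxan-4-one, propargylic carbinol undefined | O=C1O[C@@H](C(C)(C)C)O[C@@H](C(C)C)[C@]1(CC=C(C)C)C(O)C#CCC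
F6 | step 11 | 2,4,6-trihydroxy-3-(3-methylbut-2-en-1-yl)-5-(2-methylpropanoyl)benzaldehyde | CC(C)=CCc1c(O)c(C=O)c(O)c(C(=O)C(C)C)c1O
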